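## Structural features

The target is a 2'-hydroxy-β-hydroxydihydrochalcone. A C(=O)–CH2–CH(OH) chain joins C5 of a 2,3-dihydrobenzofuran (benzene ring A fused to dihydrofuran ring B; O1, C2, C3, C3a, C4–C7, C7a) to C6 of a 2,2-dimethylchroman (benzene ring C fused to dihydropyran ring D). Ring A carries a free phenol at C6, ortho to the ketone, and ring B carries a 2-hydroxypropan-2-yl group at C2. There are two stereocentres, C2 of ring B and the carbinol carbon of the chain, both S; they lie seven bonds apart across ring A, so neither can direct the other and each must be set by a reagent. The fragile part is the aldol unit: the β-hydroxy ketone can undergo retro-aldol cleavage or lose water to the chalcone, the carbinol is a para-alkoxybenzylic alcohol that ionises in acid, and the ortho-phenol can then close a flavanone. The tertiary alcohol next to C2 is also sensitive to acid. The real difficulty is the isolated stereocentre at C2, flanked by O1 and a fully substituted carbinol carbon with nothing nearby to relay chirality, followed by attaching the acyl chain at C5 and not at C7. The key step exploits two facts: C2 is an ether carbon whose C–H bond is weakened by O1 in the open-chain aryl ether, and C3 is a benzylic carbon that can begin as the aldehyde carbon of a salicylaldehyde ether, the two carbons standing 1,5 to each other across O1, C7a and C3a.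

## Logic of the disconnections

**20 back to 18 (through 19).** The two O–Si bonds are cut first, then the O–CH2 bond of the benzyl ether on ring A. The aldol unit and the ortho-phenol are the only sensitive functions, so they stay masked until only deprotection remains. Every earlier intermediate is then a robust ether. The forward steps must remove benzyl without reducing the benzylic C–O bond of the carbinol or the ketone, and must remove silicon close to neutral pH.

**18 to 8 and 16 (through 17).** The C5–C(=O) bond is cut. It is the one bond that divides the molecule into two halves of similar size with one stereocentre each, and it pairs an acyl electrophile with an aryl nucleophile. The gain is convergence. The demand is a carbanion at C5 and nowhere else, which is why 8 carries bromine at C5. A precursor with hydrogen at C5 would leave a later acylation to choose between C5 and C7 and would cost a step, so the bromine is brought in with 1 and rides through as a spectator. The acyl partner must react once and keep its β-oxygen, hence the N-methoxy-N-methyl amide and the silyl ether in 16.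

**8 to 6 (through 7).** The C3–C2 bond of ring B is cut, which opens the ring and removes the C2 stereocentre. C3 is traced to an aldehyde carbon and C2 to an O–CH2 group, so 6 is achiral and open-chain. One forward step returns one ring, one skeletal bond and one stereocentre. The demand is catalyst control over a prochiral radical, hydrogen abstraction only from the O–CH2 group, and inertness of bromide, benzyl ether and silyl ether. Descriptor check: at C2 the order O1 > C(O,C,C) > C3 > H holds in 8, 18, 19 and 20 alike, so S in 8 is S in 20; the C4 oxygen of the benzaldehyde becomes the C6 oxygen of ring A.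

**6 to 4 (through 5).** The C=N bond and the O–Si bond are cut. The hydrazone is only the storage form of the diazo group, and the silyl ether hides the tertiary O–H from the radical step. The forward steps are a condensation and a silylation that must leave the aldehyde alone.

**4 to 2 and 3.** The ArO–CH2 bond is cut. All four carbons of the C2 side arm, with the tertiary oxygen, come from 3. The phenoxide must attack the CH2 of the epoxide.

**2 to 1.** The O–CH2Ph bond is cut. The forward step must distinguish the two phenols of 1.

**16 to 14 (through 15).** The O–Si bond and the N–C(=O) bond are cut, leading back to a β-hydroxy ester. The amide must be formed without disturbing the carbinol.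

**14 to 13.** The C–H bond at the carbinol carbon is cut, turning the stereocentre into a prochiral ketone. The forward step is a catalytic hydrogenation that must choose one face.

**13 to 11 and 12.** The CH2–CO2Me bond is cut; the ketone carbon of 20 comes from 12. The forward step is an enolate acylation.

**11 to 9 and 10.** The C4–C4a and O1–C2 bonds of ring D are cut. Both partners are commodity chemicals. The forward step must alkylate a phenol ring that is deactivated by the acetyl group.

## Other disconnections considered

**Alternative 1:** The cut is through C4–C3 and O1–C2 of ring D. In the forward step, heating 4-hydroxy-3-(hydroxymethyl)benzaldehyde A1 would expel water and unmask a heterodiene, which would add 2-methylpropene A2 in an inverse-demand hetero-Diels–Alder reaction to give 2,2-dimethylchroman-6-carbaldehyde A3.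
- In favour: the polarity of the cycloaddition fixes the regiochemistry (oxygen to the disubstituted carbon), and no acid is involved. On this point it is better than step 6, which must push a Friedel–Crafts-type alkylation onto an acetyl-deactivated phenol.
- Against: A2 is a gas and the reaction needs a sealed vessel well above 150 °C, where the heterodiene also oligomerises. A1 is not a commodity phenol. A3 is an aldehyde, so the carbinol centre would have to come from an auxiliary-controlled acetate aldol reaction, not from a catalytic hydrogenation.
- Comparison: structurally it solves only the achiral ring D and leaves C2 of ring B untouched. Mechanistically it is a clean thermal pericyclic process, equal to step 6 in reliability. In step count, A3 could reach 15 in about two steps against three from 11, but the preparation of A1 uses up that gain, so the two are about equal. It cannot carry the strategy because the hard stereocentre remains.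

**Alternative 2:** The cut is through C3a–C3 and O1–C2 of ring B. In the forward step, zerovalent palladium from Pd2(dba)3 and a chiral phosphine would insert into the C–I bond of 1-(2,4-dihydroxy-5-iodophenyl)ethanone A4. The arylpalladium species would add to the less substituted double bond of 10, and the neighbouring phenoxide would close on the π-allyl complex to give (S)-1-[6-hydroxy-2-(prop-1-en-2-yl)-2,3-dihydro-1-benzofuran-5-yl]ethanone A5. Mukaiyama hydration (Co(acac)2, silane, O2) would lead to (S)-1-[6-hydroxy-2-(2-hydroxypropan-2-yl)-2,3-dihydro-1-benzofuran-5-yl]ethanone A6, and an aldol reaction with A3 would finish 20.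
- In favour: ring B, the C2 stereocentre, the C5 acyl carbon and the free C6 phenol arrive in one step without protecting groups. The reaction type is known for ortho-halophenols and 1,3-dienes, which is better precedent than step 5 has. The route would be several steps shorter, so it is better in step economy.
- Against: the endgame rests on an enantioselective acetate-type aldol reaction of a methyl ketone bearing a free ortho-phenol with an electron-rich aldehyde. Unsubstituted enolates give modest facial control, and the product is the very aldol that dehydrates and cyclises most easily. The regiochemistry of insertion into 10 and the enantioselectivity with an unprotected keto-phenol are further open points.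
- Comparison: both plans make ring B and C2 in one ligand-controlled step and are equal there. Alternative 2 forms two bonds where step 5 forms one. The chosen plan is better at the carbinol centre, which it sets by hydrogenation of 13 on a small, stable molecule and then carries protected.

**Alternative 3:** The cut is through C3–C2 and O1–C2 of ring B, with C2 supplied by a one-carbon ylide. In the forward step, base would expel sulfinate from 5-(allyloxy)-4-bromo-2-[(4-methylbenzenesulfonyl)methyl]phenol A7, ethyl (dimethylsulfuranylidene)acetate A8 would add to the exocyclic methylene of the resulting heterodiene, and the phenoxide would displace dimethyl sulfide to give ethyl (S)-6-(allyloxy)-5-bromo-2,3-dihydro-1-benzofuran-2-carboxylate A9.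
- In favour: the mechanism is ionic and well understood, runs at ambient temperature, and is known on this substrate class in racemic form, which is better precedent than step 5 has. A9 carries bromine at C5, the same handle as 8, so the two are equal on that point.
- Against: C2 in A9 is α to both an ester and an aryloxy oxygen and is formed in base, so its configuration is at risk as it forms and again when methyl Grignard reagent converts the ester to the tertiary alcohol. Enantiocontrol would need a stoichiometric chiral sulfide or a catalyst acting on an intermolecular addition to a flat heterodiene. A7 needs about four steps, and A9 needs a Grignard addition and a silylation before it could join 16 as 8 does.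
- Comparison: structurally it builds the same ring with two bonds. It is better in precedent for the bond formation and worse for the integrity of the stereocentre, which in 8 has no acidifying neighbour. It would be about two steps longer.

Key step: step 5

Assumption: 5-bromo-2,4-dihydroxybenzaldehyde 1 is taken as a catalogue building block.

## Route

**Step 1**
Reactants: 1 5-bromo-2,4-dihydroxybenzaldehyde
Product: 2 4-(benzyloxy)-5-bromo-2-hydroxybenzaldehyde
Conditions: BnBr (1.05 equiv), NaHCO3, KI (cat.), MeCN, 80 °C
Reagents that add atoms: benzyl bromide, BrCc1ccccc1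
Why: Williamson etherification under bicarbonate: only the C4 hydroxyl, para to the formyl group and next to bromine, is acidic and free enough to be ionised, while the C2 hydroxyl is held in a hydrogen bond to the carbonyl, so mono-benzylation at the C4 oxygen is expected.

**Step 2**
Reactants: 2 4-(benzyloxy)-5-bromo-2-hydroxybenzaldehyde; 3 2,2-dimethyloxirane
Product: 4 4-(benzyloxy)-5-bromo-2-(2-hydroxy-2-methylpropoxy)benzaldehyde
Conditions: K2CO3 (0.3 equiv), 3 (4 equiv), DMF, 100 °C, sealed tube
Reagents that add atoms: none
Why: Base-mediated SN2 ring opening of the epoxide by the phenoxide at the unsubstituted CH2; attack at the fully substituted carbon is sterically excluded under basic conditions, and the base is regenerated by proton transfer from the next phenol.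

**Step 3**
Reactants: 4 4-(benzyloxy)-5-bromo-2-(2-hydroxy-2-methylpropoxy)benzaldehyde
Product: 5 4-(benzyloxy)-5-bromo-2-[2-methyl-2-(triethylsilyloxy)propoxy]benzaldehyde
Conditions: Et3SiOTf, 2,6-lutidine, CH2Cl2, −78 to 0 °C
Reagents that add atoms: triethylsilyl trifluoromethanesulfonate, CC[Si](CC)(CC)OS(=O)(=O)C(F)(F)F
Why: Silylation of a tertiary alcohol with a silyl triflate and a hindered pyridine base; the aldehyde and aryl ethers are inert at low temperature, and the silyl ether removes the O–H group before the radical step.

**Step 4**
Reactants: 5 4-(benzyloxy)-5-bromo-2-[2-methyl-2-(triethylsilyloxy)propoxy]benzaldehyde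
Product: 6 N'-{(E)-[4-(benzyloxy)-5-bromo-2-[2-methyl-2-(triethylsilyloxy)propoxy]phenyl]methylidene}-4-methylbenzenesulfonohydrazide
Conditions: TsNHNH2, MeOH, rt
Reagents that add atoms: 4-methylbenzenesulfonohydrazide, Cc1ccc(cc1)S(=O)(=O)NN
Why: Condensation of an aldehyde with a sulfonyl hydrazide to the hydrazone; the E isomer is the thermodynamic one, and either isomer would give the same diazo compound.

**Step 5**
Reactants: 6 N'-{(E)-[4-(benzyloxy)-5-bromo-2-[2-methyl-2-(triethylsilyloxy)propoxy]phenyl]methylidene}-4-methylbenzenesulfonohydrazide
Product: 8 (S)-6-(benzyloxy)-5-bromo-2-[2-(triethylsilyloxy)propan-2-yl]-2,3-dihydro-1-benzofuran, via aryldiazomethane 7 (not isolated)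
Conditions: [Co(Por*)] (2–5 mol%; Por* = 5,15-bis(3,5-di-tert-butylphenyl)-10,20-bis[2,6-bis(2,2-dimethylcyclopropanecarboxamido)phenyl]porphyrinate, single antipode chosen for S at C2), Cs2CO3 (2 equiv), 1,4-dioxane, 40–60 °C, N2
Reagents that add atoms: none
Why: Proposed new method: Cs2CO3 converts 6 into the aryldiazomethane 7 by loss of sulfinate, and the divalent cobalt centre of [Co(Por*)] activates 7 with loss of N2 to an α-cobalt benzylic radical at the future C3 (cobalt formally trivalent); this radical takes a hydrogen atom from the O–CH2 group by 1,5-hydrogen atom transfer through a six-membered transition state, and the resulting α-aryloxy radical at C2 displaces cobalt at C3, forming C3–C2 and returning divalent cobalt. The closest known reaction type is the cobalt metalloradical intramolecular C–H alkylation of diazo compounds generated in situ from aldehyde tosylhydrazones, which gives 2-substituted five-membered rings when the C–H bond is benzylic, allylic or next to nitrogen; here the C–H bond is activated only by the ether oxygen and stands next to a fully substituted carbon. Ring B closes in the 5-exo-tet mode, a homolytic substitution at the cobalt-bound carbon. C2 is the only new stereocentre: the C2 radical is planar and the substrate is achiral, so the configuration is set by the chiral cavity of Por* during the ring-closing substitution, possibly helped by hydrogen bonding of its amide N–H groups to the ether oxygen. Site selectivity is secured by geometry, since only the O–CH2 hydrogens stand 1,5 to the radical, while the benzylic hydrogens of the benzyl ether and the C–H bonds of the silyl group are out of reach. Chemoselectivity rests on the radical, non-electrophilic character of the cobalt carbene, which should leave the aryl bromide, the ether oxygens (no ylide formation) and the silyl ether alone. Slow release of 7 at moderate temperature should keep azine formation and the uncatalysed racemic insertion low.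

**Step 6**
Reactants: 9 1-(4-hydroxyphenyl)ethanone; 10 isoprene (2-methylbuta-1,3-diene)
Product: 11 1-(2,2-dimethylchroman-6-yl)ethanone
Conditions: polyphosphoric acid, 10 (excess), xylene, 30–35 °C
Reagents that add atoms: none
Why: Acid-catalysed chroman annulation of a phenol with a 1,3-diene: Friedel–Crafts prenylation ortho to the hydroxyl (para is blocked by acetyl and both ortho positions are equivalent), then Markovnikov addition of the phenol O–H to the prenyl double bond through the tertiary cation closes ring D.

**Step 7**
Reactants: 11 1-(2,2-dimethylchroman-6-yl)ethanone; 12 dimethyl carbonate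
Product: 13 methyl 3-(2,2-dimethylchroman-6-yl)-3-oxopropanoate
Conditions: NaH, 12 (excess), THF, reflux; then aq. HCl
Reagents that add atoms: none
Why: Crossed Claisen condensation (C-acylation of the methyl ketone enolate by the carbonate), driven to completion by deprotonation of the β-keto ester product.

**Step 8**
Reactants: 13 methyl 3-(2,2-dimethylchroman-6-yl)-3-oxopropanoate
Product: 14 methyl (S)-3-(2,2-dimethylchroman-6-yl)-3-hydroxypropanoate
Conditions: RuCl2[(R)-BINAP] (1 mol%), H2 (10 bar), MeOH, 50 °C
Reagents that add atoms: none
Why: Noyori asymmetric hydrogenation of a β-keto ester; with the (R)-BINAP complex of divalent ruthenium the ester-chelated ketone should take hydride on the face that gives the S carbinol for an aryl ketone (aryl outranks the CH2CO2Me arm), which sets the second stereocentre.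

**Step 9**
Reactants: 14 methyl (S)-3-(2,2-dimethylchroman-6-yl)-3-hydroxypropanoate
Product: 15 (S)-3-(2,2-dimethylchroman-6-yl)-3-hydroxy-N-methoxy-N-methylpropanamide
Conditions: MeNH(OMe)·HCl (3 equiv), i-PrMgCl (excess), THF, −20 to 0 °C; aq. NH4Cl
Reagents that add atoms: N,O-dimethylhydroxylamine hydrochloride, CNOC.Cl
Why: Weinreb amide formation by aminolysis of the ester with the chloromagnesium amide made in situ; the magnesium alkoxide of the free carbinol is tolerated at low temperature and the stereocentre is not touched.

**Step 10**
Reactants: 15 (S)-3-(2,2-dimethylchroman-6-yl)-3-hydroxy-N-methoxy-N-methylpropanamide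
Product: 16 (S)-3-(2,2-dimethylchroman-6-yl)-N-methoxy-N-methyl-3-(triethylsilyloxy)propanamide
Conditions: Et3SiCl, imidazole, DMF, 0 °C to rt
Reagents that add atoms: chlorotriethylsilane, CC[Si](Cl)(CC)CC
Why: Silylation of the secondary benzylic alcohol (silyl chloride, imidazole), so that the carbinol survives the aryllithium and cannot eliminate or undergo retro-aldol cleavage later.

**Step 11**
Reactants: 8 (S)-6-(benzyloxy)-5-bromo-2-[2-(triethylsilyloxy)propan-2-yl]-2,3-dihydro-1-benzofuran; 16 (S)-3-(2,2-dimethylchroman-6-yl)-N-methoxy-N-methyl-3-(triethylsilyloxy)propanamide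
Product: 18 (S)-1-[(S)-6-(benzyloxy)-2-[2-(triethylsilyloxy)propan-2-yl]-2,3-dihydro-1-benzofuran-5-yl]-3-(2,2-dimethylchroman-6-yl)-3-(triethylsilyloxy)propan-1-one, via aryllithium 17 (not isolated)
Conditions: n-BuLi, THF, −78 °C; then 16, −78 to −20 °C; aq. NH4Cl
Reagents that add atoms: none
Why: Bromine–lithium exchange is faster than any deprotonation at −78 °C and gives 17, which adds once to the amide; the five-membered lithium chelate of the tetrahedral adduct holds until work-up, so the ketone forms without over-addition (Weinreb ketone synthesis) and neither stereocentre is involved.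

**Step 12**
Reactants: 18 (S)-1-[(S)-6-(benzyloxy)-2-[2-(triethylsilyloxy)propan-2-yl]-2,3-dihydro-1-benzofuran-5-yl]-3-(2,2-dimethylchroman-6-yl)-3-(triethylsilyloxy)propan-1-one
Product: 19 (S)-3-(2,2-dimethylchroman-6-yl)-1-[(S)-6-hydroxy-2-[2-(triethylsilyloxy)propan-2-yl]-2,3-dihydro-1-benzofuran-5-yl]-3-(triethylsilyloxy)propan-1-one
Conditions: H2 (1 atm), Pd/C (10%), EtOAc, rt
Reagents that add atoms: none
Why: Catalytic hydrogenolysis of an aryl benzyl ether over Pd/C; in ethyl acetate without acid the silyl-protected benzylic C–O bond and the electron-rich aryl ketone should react much more slowly.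

**Step 13**
Reactants: 19 (S)-3-(2,2-dimethylchroman-6-yl)-1-[(S)-6-hydroxy-2-[2-(triethylsilyloxy)propan-2-yl]-2,3-dihydro-1-benzofuran-5-yl]-3-(triethylsilyloxy)propan-1-one
Product: 20 (S)-3-(2,2-dimethylchroman-6-yl)-3-hydroxy-1-[(S)-6-hydroxy-2-(2-hydroxypropan-2-yl)-2,3-dihydro-1-benzofuran-5-yl]propan-1-one
Conditions: HF·pyridine, pyridine, THF, 0 °C to rt
Reagents that add atoms: none
Why: Fluoride-mediated cleavage of both triethylsilyl ethers, driven by Si–F bond formation; buffering with pyridine keeps the medium near neutral, so the β-hydroxy ketone should neither ionise at the benzylic carbinol nor undergo retro-aldol cleavage.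

## Compound list

1 | 5-bromo-2,4-dihydroxybenzaldehyde | O=Cc1cc(Br)c(O)cc1O | starting material
2 | 4-(benzyloxy)-5-bromo-2-hydroxybenzaldehyde | O=Cc1cc(Br)c(OCc2ccccc2)cc1O | intermediate
3 | 2,2-dimethyloxirane | CC1(C)CO1 | starting material
4 | 4-(benzyloxy)-5-bromo-2-(2-hydroxy-2-methylpropoxy)benzaldehyde | O=Cc1cc(Br)c(OCc2ccccc2)cc1OCC(C)(C)O | intermediate
5 | 4-(benzyloxy)-5-bromo-2-[2-methyl-2-(triethylsilyloxy)propoxy]benzaldehyde | O=Cc1cc(Br)c(OCc2ccccc2)cc1OCC(C)(C)O[Si](CC)(CC)CC | intermediate
6 | N'-{(E)-[4-(benzyloxy)-5-bromo-2-[2-methyl-2-(triethylsilyloxy)propoxy]phenyl]methylidene}-4-methylbenzenesulfonohydrazide | Cc1ccc(cc1)S(=O)(=O)N/N=C/c1cc(Br)c(OCc2ccccc2)cc1OCC(C)(C)O[Si](CC)(CC)CC | intermediate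
7 | [4-(benzyloxy)-5-bromo-2-[2-methyl-2-(triethylsilyloxy)propoxy]phenyl]diazomethane | [N-]=[N+]=Cc1cc(Br)c(OCc2ccccc2)cc1OCC(C)(C)O[Si](CC)(CC)CC | intermediate (not isolated)
8 | (S)-6-(benzyloxy)-5-bromo-2-[2-(triethylsilyloxy)propan-2-yl]-2,3-dihydro-1-benzofuran | Brc1cc2c(cc1OCc3ccccc3)O[C@H](C(C)(C)O[Si](CC)(CC)CC)C2 | intermediate
9 | 1-(4-hydroxyphenyl)ethanone | CC(=O)c1ccc(O)cc1 | starting material
10 | isoprene (2-methylbuta-1,3-diene) | C=CC(C)=C | starting material
11 | 1-(2,2-dimethylchroman-6-yl)ethanone | CC1(C)CCc2cc(C(C)=O)ccc2O1 | intermediate
12 | dimethyl carbonate | COC(=O)OC | starting material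
13 | methyl 3-(2,2-dimethylchroman-6-yl)-3-oxopropanoate | CC1(C)CCc2cc(C(=O)CC(=O)OC)ccc2O1 | intermediate
14 | methyl (S)-3-(2,2-dimethylchroman-6-yl)-3-hydroxypropanoate | CC1(C)CCc2cc([C@@H](O)CC(=O)OC)ccc2O1 | intermediate
15 | (S)-3-(2,2-dimethylchroman-6-yl)-3-hydroxy-N-methoxy-N-methylpropanamide | CC1(C)CCc2cc([C@@H](O)CC(=O)N(C)OC)ccc2O1 | intermediate
16 | (S)-3-(2,2-dimethylchroman-6-yl)-N-methoxy-N-methyl-3-(triethylsilyloxy)propanamide | CC1(C)CCc2cc([C@@H](O[Si](CC)(CC)CC)CC(=O)N(C)OC)ccc2O1 | intermediate
17 | [(S)-6-(benzyloxy)-2-[2-(triethylsilyloxy)propan-2-yl]-2,3-dihydro-1-benzofuran-5-yl]lithium | [Li]c1cc2c(cc1OCc3ccccc3)O[C@H](C(C)(C)O[Si](CC)(CC)CC)C2 | intermediate (not isolated)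
18 | (S)-1-[(S)-6-(benzyloxy)-2-[2-(triethylsilyloxy)propan-2-yl]-2,3-dihydro-1-benzofuran-5-yl]-3-(2,2-dimethylchroman-6-yl)-3-(triethylsilyloxy)propan-1-one | CC1(C)CCc2cc([C@@H](O[Si](CC)(CC)CC)CC(=O)c3cc4c(cc3OCc5ccccc5)O[C@H](C(C)(C)O[Si](CC)(CC)CC)C4)ccc2O1 | intermediate
19 | (S)-3-(2,2-dimethylchroman-6-yl)-1-[(S)-6-hydroxy-2-[2-(triethylsilyloxy)propan-2-yl]-2,3-dihydro-1-benzofuran-5-yl]-3-(triethylsilyloxy)propan-1-one | CC1(C)CCc2cc([C@@H](O[Si](CC)(CC)CC)CC(=O)c3cc4c(cc3O)O[C@H](C(C)(C)O[Si](CC)(CC)CC)C4)ccc2O1 | intermediate
20 | (S)-3-(2,2-dimethylchroman-6-yl)-3-hydroxy-1-[(S)-6-hydroxy-2-(2-hydroxypropan-2-yl)-2,3-dihydro-1-benzofuran-5-yl]propan-1-one | CC1(C)CCc2cc([C@@H](O)CC(=O)c3cc4c(cc3O)O[C@H](C(C)(C)O)C4)ccc2O1 | target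

## Step count

Total: 13 steps. Longest linear sequence: 8 steps (steps 1–5, 11–13; the chroman branch, steps 6–10, 11–13, is equally long).

## Least certain steps

**Step 5 (key step, Proposed new method).** Hydrogen atom transfer from the hindered CH2, which is activated only by the ether oxygen, may be slower than coupling of the cobalt carbene radical with a second molecule of 7 or than uncatalysed thermal decomposition of 7. Facial control in the ring-closing substitution next to the bulky silyloxy carbon may also be poor. The fallback uses known chemistry, sets out from 2 and returns at 8 in the same number of steps.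
- Rap–Stoermer condensation of 2 with chloroacetone (K2CO3, DMF, 80 °C) should give 1-[6-(benzyloxy)-5-bromo-1-benzofuran-2-yl]ethanone F1.
- MeMgBr (THF, 0 °C) should give 2-[6-(benzyloxy)-5-bromo-1-benzofuran-2-yl]propan-2-ol F2.
- Et3SiOTf and 2,6-lutidine should give 6-(benzyloxy)-5-bromo-2-[2-(triethylsilyloxy)propan-2-yl]-1-benzofuran F3.
- Asymmetric hydrogenation of the furan C2=C3 bond, a known reaction type for 2-substituted benzofurans, with [Ir(cod)(L*)][B(C6H3(CF3)2)4] (L* = chiral pyridine–phosphinite, antipode chosen for S), H2 (50 bar), CH2Cl2, should give 8.

**Step 11.** The basic aryllithium 17 may deprotonate 16 next to the amide, with loss of silanolate to the unsaturated amide. If the exchange mixture warms, proton transfer from the benzyl CH2 to the aryl carbanion may occur instead of addition. The fallback sets out from 16 and 8 and returns at 18. Reduction of 16 with i-Bu2AlH (THF, −78 °C) should give (S)-3-(2,2-dimethylchroman-6-yl)-3-(triethylsilyloxy)propanal F4. Addition of 17 (from 8 and n-BuLi as before) to this more electrophilic and less enolisable partner should give (3S)-1-[(S)-6-(benzyloxy)-2-[2-(triethylsilyloxy)propan-2-yl]-2,3-dihydro-1-benzofuran-5-yl]-3-(2,2-dimethylchroman-6-yl)-3-(triethylsilyloxy)propan-1-ol F5 as a pair of epimers at C1. Oxidation with Dess–Martin periodinane (NaHCO3, CH2Cl2) would remove that centre and give 18.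

**Step 6.** Ring alkylation of the acetyl-deactivated phenol may be too slow, so that oligomerisation of 10, O-prenylation or double alkylation wins. The fallback sets out from 9 and returns at 11. Alkylation of 9 with 3-chloro-3-methylbut-1-yne (K2CO3, KI, acetone, reflux) should give 1-{4-[(2-methylbut-3-yn-2-yl)oxy]phenyl}ethanone F6. Heating in N,N-diethylaniline at 190 °C (propargyl Claisen rearrangement, hydrogen shift and 6π electrocyclisation) should give 1-(2,2-dimethyl-2H-chromen-6-yl)ethanone F7. Hydrogenation of the ring D double bond (H2, Pd/C, EtOAc) should give 11.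

**Step 12.** Reductive cleavage of the benzylic C–O bond at the carbinol, or reduction of the aryl ketone, may accompany the debenzylation. The fallback replaces reduction by chelation-directed Lewis-acid dealkylation. MgBr2·OEt2 in toluene–ether at about 60 °C binds the ketone oxygen and the neighbouring ether oxygen, and bromide removes the benzyl group by SN2 attack. This is a known selective cleavage of benzyl ethers ortho to a carbonyl group. It sets out from 18 and returns at 19 without passing through any compound outside the list (F0).

**Step 13.** With the phenol free, the carbinol may be lost by acid-promoted ionisation (flavanone closure through the ortho-phenol, or dehydration to the chalcone) or by base-promoted retro-aldol cleavage during desilylation. The fallback reverses the order of the last two operations, so that fluoride acts while the phenol is still benzylated. It sets out from 18 and returns at 20. HF·pyridine with pyridine in THF should give (S)-1-[(S)-6-(benzyloxy)-2-(2-hydroxypropan-2-yl)-2,3-dihydro-1-benzofuran-5-yl]-3-(2,2-dimethylchroman-6-yl)-3-hydroxypropan-1-one F8. Neutral hydrogenolysis (H2, Pd/C, EtOAc), in which an aryl benzyl ether reacts well before a benzylic alcohol in the absence of acid, should then give 20.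

## Further compounds

F1 | step 5 | 1-[6-(benzyloxy)-5-bromo-1-benzofuran-2-yl]ethanone | CC(=O)c1cc2cc(Br)c(OCc3ccccc3)cc2o1
F2 | step 5 | 2-[6-(benzyloxy)-5-bromo-1-benzofuran-2-yl]propan-2-ol | CC(C)(O)c1cc2cc(Br)c(OCc3ccccc3)cc2o1
F3 | step 5 | 6-(benzyloxy)-5-bromo-2-[2-(triethylsilyloxy)propan-2-yl]-1-benzofuran | CC(C)(O[Si](CC)(CC)CC)c1cc2cc(Br)c(OCc3ccccc3)cc2o1
F4 | step 11 | (S)-3-(2,2-dimethylchroman-6-yl)-3-(triethylsilyloxy)propanal | CC1(C)CCc2cc([C@@H](O[Si](CC)(CC)CC)CC=O)ccc2O1
F5 | step 11 | (3S)-1-[(S)-6-(benzyloxy)-2-[2-(triethylsilyloxy)propan-2-yl]-2,3-dihydro-1-benzofuran-5-yl]-3-(2,2-dimethylchroman-6-yl)-3-(triethylsilyloxy)propan-1-ol (both epimers at C1) | CC1(C)CCc2cc([C@@H](O[Si](CC)(CC)CC)CC(O)c3cc4c(cc3OCc5ccccc5)O[C@H](C(C)(C)O[Si](CC)(CC)CC)C4)ccc2O1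
F6 | step 6 | 1-{4-[(2-methylbut-3-yn-2-yl)oxy]phenyl}ethanone | CC(=O)c1ccc(OC(C)(C)C#C)cc1
F7 | step 6 | 1-(2,2-dimethyl-2H-chromen-6-yl)ethanone | CC(=O)c1ccc2OC(C)(C)C=Cc2c1
F0 | step 12 | none | none
F8 | step 13 | (S)-1-[(S)-6-(benzyloxy)-2-(2-hydroxypropan-2-yl)-2,3-dihydro-1-benzofuran-5-yl]-3-(2,2-dimethylchroman-6-yl)-3-hydroxypropan-1-one | CC1(C)CCc2cc([C@@H](O)CC(=O)c3cc4c(cc3OCc5ccccc5)O[C@H](C(C)(C)O)C4)ccc2O1
A1 | alternative 1 | 4-hydroxy-3-(hydroxymethyl)benzaldehyde | O=Cc1ccc(O)c(CO)c1
A2 | alternative 1 | 2-methylpropene | C=C(C)C
A3 | alternative 1 | 2,2-dimethylchroman-6-carbaldehyde | CC1(C)CCc2cc(C=O)ccc2O1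
A4 | alternative 2 | 1-(2,4-dihydroxy-5-iodophenyl)ethanone | CC(=O)c1cc(I)c(O)cc1O
A5 | alternative 2 | (S)-1-[6-hydroxy-2-(prop-1-en-2-yl)-2,3-dihydro-1-benzofuran-5-yl]ethanone | CC(=O)c1cc2c(cc1O)O[C@H](C(C)=C)C2
A6 | alternative 2 | (S)-1-[6-hydroxy-2-(2-hydroxypropan-2-yl)-2,3-dihydro-1-benzofuran-5-yl]ethanone | CC(=O)c1cc2c(cc1O)O[C@H](C(C)(C)O)C2
A7 | alternative 3 | 5-(allyloxy)-4-bromo-2-[(4-methylbenzenesulfonyl)methyl]phenol | Cc1ccc(cc1)S(=O)(=O)Cc1cc(Br)c(OCC=C)cc1O
A8 | alternative 3 | ethyl (dimethylsulfuranylidene)acetate | CCOC(=O)C=S(C)C
A9 | alternative 3 | ethyl (S)-6-(allyloxy)-5-bromo-2,3-dihydro-1-benzofuran-2-carboxylate | Brc1cc2c(cc1OCC=C)O[C@H](C(=O)OCC)C2
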